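Locants used throughout are those of the target: C1 is the quaternary oxirane carbon carrying the C7 methylene, C2 carries OMe, C3 carries OBz, C4=C5 is the alkene and C6 is the oxirane CH. Descriptors quoted for intermediates refer to these locants.

## Analysis of the target

The target 22 is a 7-oxabicyclo[4.1.0]hept-4-ene: a cyclohexene (C4=C5) with an oxirane across C1–C6, a benzoyloxymethyl group (C7) on C1, a methyl ether at C2 and an allylic benzoate at C3. The four stereocentres C6, C1, C2 and C3 are contiguous and have the configuration (1R,2S,3R,6R). The oxirane oxygen and the C2 methoxy lie on one face of the ring; C7 and the C3 benzoate lie on the other, so C2–O and C3–O are trans. The vinyl oxirane (tertiary at C1, allylic at C6) opens with acid or in SN2′ fashion, and the two benzoates are open to hydrolysis and acyl migration under base. The difficulty is that five of six ring carbons are functionalised, that three neighbouring oxygens must end as ether, ester and oxirane, and that the absolute configuration hinges on the fully substituted carbinol carbon C1. The plan rests on one feature: C1, with its oxygen and C7, is flanked by the oxygenated carbons C2 and C6, as the carbinol carbon of a 4-substituted 4-hydroxycyclohexadienone is flanked by two enone β-carbons. The cis relation of C1–O and C2–O is what a short tether from the C1 oxygen to C2 must give, and that tether then shields one face for the later reactions at C3 and C6.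

## Retrosynthetic reasoning

The last bond cut is the ester C–O at C3, so 22 comes from the allylic alcohol 20 and 21. Leaving this acylation to the end keeps an α-acyloxy ketone out of the basic peroxide and Wharton steps, where acyl loss and elimination would compete. The forward reaction only has to acylate the one free secondary hydroxyl without touching the vinyl oxirane.

In 20 the C6–O bond of the oxirane is cut. The oxygen stays on C1, where it has been since the quinol stage, and C6 becomes a carbon with a sulfonate on the opposite face (18). Cutting C6–O and not C1–O leaves the quaternary stereocentre untouched and reduces oxirane formation to an anti displacement. The silyl ether at C3 is taken off in the same flask (via 19).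

The O–CH3 bond at C2 is cut next, giving diol 17. The forward alkylation must choose the secondary C2 hydroxyl over the tertiary C1 hydroxyl under conditions too weakly basic to close the hydroxy mesylate early.

In 17 both C–O bonds to a one-carbon bridge are restored, giving the methylene acetal 15 (forward via 16, with release of 5). Keeping the acetal carbon as the methyl group by reductive opening would be shorter. It is not relied on, because an acid activator binds the less hindered C2 oxygen and would leave the carbon on the tertiary C1 oxygen. The acetal is therefore removed and the methyl group added separately.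

The S–O bond of the mesylate is cut to give alcohol 14.

In 14 the C4 carbonyl is reinstated and the C6 hydroxyl becomes the distal C–O bond of a C5–C6 oxirane (11; forward via 12 and 13). This Wharton transposition delivers C4=C5 and C6–OH together and carries the C6 configuration over unchanged from the oxirane.

The C5–O and C6–O bonds of 11 are cut to the enone 10. The forward nucleophilic epoxidation must come from the face opposite the C1 oxygen, so that the C6 oxygen can later leave anti to it.

The C3–O bond of 10 is cut, through the oxirane 9 and the silyl dienol ether 8, back to 7. C3 is the only enolisable position of 7 (C5 is vinylic, C1 is quaternary), so no regiocontrol is needed, and the silyl group of the enol ether ends as the protecting group on the C3 oxygen.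

The central cut removes the C2–O bond and the two C–O bonds of the acetal carbon of 7, giving the dienone 4 and 5 (forward via 6). It is made here because it is the only disconnection that erases both stereocentres at once and leaves a precursor with a mirror plane through C1 and C4. The forward reaction must therefore choose between two enantiotopic enones.

Finally the C1–O bond of 4 is cut to the phenol 3 (oxidative dearomatisation), and the ester bond of 3 to 1 and 2.

## Alternatives that were turned down

Alternative 1: The C2–O and C3–O bonds are traced back to one oxirane, and the ring to methyl 1-hydroxycyclohexa-2,5-diene-1-carboxylate A2. A2 would come from Birch reduction of benzoic acid A1, hydroxylation of the dienolate and esterification. In the forward key step Hf(OtBu)4 with a chiral bishydroxamic acid and an alkyl hydroperoxide would epoxidise one of the two enantiotopic alkenes of A2 on the face of the tertiary hydroxyl, giving the syn epoxy alcohol A3.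
- For it: the hydroxyl-bound metal peroxide puts the C2 oxygen cis to the C1 oxygen by construction. C2 and C3 are oxygenated in one step. Opening the oxirane at C3, remote from the quaternary carbon, with a carboxylate would give the trans C2/C3 pattern.
- Against it for 22: C7 enters as an ester carbon and must be reduced beside an oxirane and esters. The remaining alkene sits at C5=C6 with a C4 methylene, so it must be moved and C6 oxygenated anti to the hydroxyl that directs reagents syn. A2 is a skipped dienol that aromatises by loss of water.
- Comparison: this route is stronger at C3, whose oxygen comes with the key step and not from a later enol ether oxidation. The chosen plan offers C7 at the right oxidation level from the start, a key product in which C1–O and C2–O are already protected, and an enone placed so that C3 and C6 are reached without moving an alkene against a directing group.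

Alternative 2: The C1–O bond (with C6–O) is cut back to the arene itself. In the forward key step whole cells of Ralstonia eutropha B9, which have the benzoate 1,2-dioxygenase but lack the diol dehydrogenase, would add both atoms of dioxygen cis across C1 and C6 of benzoic acid A1. The product would be (1S,2R)-1,2-dihydroxycyclohexa-3,5-diene-1-carboxylic acid A4 as a single enantiomer.
- For it: C1 is obtained with the right absolute configuration in one operation, with no catalyst tuning. The C4=C5 alkene is already part of the diene. C2=C3 lies next to the tertiary hydroxyl for a directed epoxidation and allylic trans opening at C3.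
- Against it for 22: the C6 hydroxyl is cis to the C1 oxygen, so the oxirane can only close after inversion at C6, an allylic carbon beside a quaternary centre where SN2′ and elimination compete. The carboxyl group must be reduced to the C7 alcohol. A4 dehydrates and aromatises readily with acid. Fermentation with a blocked mutant is not a routine laboratory operation.
- Comparison: on enantiopurity and on the number of steps to a ring with C1 defined, this route is stronger. The chosen plan offers purely chemical catalysis that can give either enantiomer, C7 already as its benzoate, and a C6 oxygen that arrives directly on the face needed for closure by the C1 oxygen.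

Alternative 3: The ring bond C5–C6 is cut and the open chain is traced to D-fructose A5. Its C3 and C4 become C2 and C3 of the target, and its ketose carbon becomes C1, carrying a spiro oxirane to C7. In the forward key step CrCl2 with catalytic NiCl2 (Nozaki–Hiyama–Kishi conditions) would add the (Z)-alkenyl iodide carbon of the iodo aldehyde A6 to its aldehyde, closing the cyclohexene as the spiro-epoxy cyclohexenol A7. A Payne rearrangement would then move the oxirane from C1–C7 to C1–C6 and free the C7 oxygen for benzoylation.
- For it: C2 and C3 come from the chiral pool with no question about absolute configuration. The chromium-mediated addition tolerates esters and ethers. The Payne relay forms the oxirane and liberates the C7 oxygen in one move.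
- Against it for 22: the sugar needs a long series of hydroxyl differentiations, a one-carbon extension at the ketose carbon, a deoxygenation and a (Z)-selective iodo-olefination before the key step. C1 and C6 still have to be set under substrate control, and C6–OH must come out trans to the spiro oxirane oxygen for the Payne step. The α-quaternary epoxy aldehyde A6 is exposed to Lewis acidic chromium salts used in excess. The Payne equilibrium has to be driven under base beside a benzoate.
- Comparison: on certainty of configuration at C2 and C3 this route is stronger. The chosen plan is far shorter, creates C1 and C2 together with a catalyst from an achiral two-step precursor, and sets C6 on a rigid bicycle and not in an open chain.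

Key step: step 3

Assumption: the sense of induction of the phosphoric acid with this quinol cannot be predicted with certainty. The route is written for the catalyst enantiomer that leads to acetal 7 in step 3; a test reaction settles the choice.

## Route

Step 1
Reactants: 1 4-hydroxybenzyl alcohol; 2 benzoic acid
Product: 3 4-hydroxybenzyl benzoate
Conditions: PPh3, DIAD, THF, 0 °C → rt
Reagents that add atoms: none
Why: Mitsunobu esterification: only the benzylic hydroxyl is activated as the alkoxyphosphonium ion and it is displaced by benzoate, the far more acidic pronucleophile, so the phenol stays free; no base is present, which avoids quinone methide formation from the p-hydroxybenzyl ester.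

Step 2
Reactants: 3 4-hydroxybenzyl benzoate
Product: 4 4-[(benzoyloxy)methyl]-4-hydroxycyclohexa-2,5-dien-1-one (the p-quinol)
Conditions: PhI(OAc)2, MeCN/H2O (3:1), 0 °C
Reagents that add atoms: water, O
Why: Oxidative dearomatisation with trivalent iodine: ligand exchange at the phenol oxygen makes the para carbon electrophilic and water adds there to give the p-quinol; the para substituent blocks quinone formation and the acetic acid set free keeps the medium non-basic.

Step 3
Reactants: 4 4-[(benzoyloxy)methyl]-4-hydroxycyclohexa-2,5-dien-1-one; 5 formaldehyde (charged as paraformaldehyde)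
Product: 7 (3aS,7aS)-7a-[(benzoyloxy)methyl]-3a,7a-dihydro-1,3-benzodioxol-5(4H)-one (cis-fused methylene acetal enone; 1S,2S in target locants), via formaldehyde hemiacetal 6 (not isolated)
Conditions: (CH2O)n, 3,3′-bis(2,4,6-triisopropylphenyl)-1,1′-binaphthyl-2,2′-diyl hydrogen phosphate (10 mol %; enantiomer as required for 7), ClCH2CH2Cl, 40 °C
Reagents that add atoms: none
Why: The tertiary hydroxyl of 4 adds reversibly to formaldehyde to give hemiacetal 6, whose new hydroxyl sits two atoms further out and can reach an enone β-carbon. The phosphoric acid holds this hydroxyl through its P=O oxygen and activates one enone carbonyl through its P–OH, the oxygen adds to C2 in an oxa-Michael reaction and the enol tautomerises to the ketone. The closest known reaction type is the chiral phosphoric acid catalysed acetalisation/oxa-Michael desymmetrisation of p-quinols and p-peroxyquinols with aldehydes. The 1,3-dioxolane closes in a 5-exo-trig mode. C1 becomes a stereocentre only because the two enones cease to be equivalent, and its configuration is set by the catalyst, whose 3,3′-aryl groups decide which enantiotopic enone fits the bound pocket. C2 is set by the ring itself, since an O–C–O bridge can span C1 and C2 only on one face, so the fusion is cis. The step needs enantiotopic group selectivity and a single addition; the mirror symmetry of 4, the absence of any other free hydroxyl and the fact that the bridged product has no hydroxyl left secure the second, and the acid is too weak to ionise the tertiary carbinol or cleave the benzoate.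

Step 4
Reactants: 7 cis-fused methylene acetal enone
Product: 8 (1S,2S)-silyl dienol ether (C3=C4–OTBS; C5=C6; C1/C2 methylene acetal intact)
Conditions: TBSOTf, Et3N, CH2Cl2, −78 → 0 °C
Reagents that add atoms: tert-butyldimethylsilyl trifluoromethanesulfonate, CC(C)(C)[Si](C)(C)OS(=O)(=O)C(F)(F)F
Why: Soft enolisation: the silyl triflate activates the carbonyl and Et3N removes a C3 proton, the only enolisable position (C5 is vinylic, C1 quaternary), so the cross-conjugated dienol ether forms without a free β-alkoxy enolate that could expel the C2 oxygen; the bulky triflate with a trialkylamine leaves the methylene acetal alone.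

Step 5
Reactants: 8 silyl dienol ether
Product: 10 (1S,2S,3S)-3-(tert-butyldimethylsilyloxy) enone (C3–OTBS trans to C2–O; C4 ketone; C5=C6), via silyloxy oxirane 9 (not isolated)
Conditions: mCPBA, NaHCO3, CH2Cl2, −20 → 0 °C
Reagents that add atoms: 3-chloroperoxybenzoic acid, OOC(=O)c1cccc(Cl)c1
Why: Rubottom oxidation: the peracid epoxidises the electron-rich C3=C4 enol ether on the convex face, anti to the allylic C2–O bond and away from the pseudo-axial C1–O bond and the acetal methylene, and oxirane 9 opens with 1,4-silyl shift to the α′-silyloxy enone; C3–O therefore ends trans to C2–O (3S) and the silyl group stays as protecting group.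

Step 6
Reactants: 10 3-silyloxy enone
Product: 11 (1R,2S,3S,5R,6S)-5,6-epoxy ketone (oxirane trans to the C1 oxygen)
Conditions: tBuOOH (decane), DBU, CH2Cl2, 0 °C
Reagents that add atoms: tert-butyl hydroperoxide, CC(C)(C)OO
Why: Weitz–Scheffer epoxidation: the peroxide anion adds to C6 and the enolate closes on the O–O bond; in the half-chair that keeps CH2OBz, C2–O and C3–OTBS pseudo-equatorial the C1–O bond is pseudo-axial, so axial attack at C6 comes anti to it on the convex face and the oxirane forms trans to the C1 oxygen; the non-aqueous conditions spare the benzoate and the silyloxy ketone is much less prone to epimerisation than an acyloxy ketone.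

Step 7
Reactants: 11 5,6-epoxy ketone
Product: 14 (1R,2S,3R,6S)-allylic alcohol (C4=C5; C6–OH trans to C1–O; C3–OTBS), via epoxy hydrazone 12 (not isolated), via alkenyl diazene 13 (not isolated)
Conditions: N2H4·H2O, AcOH, MeOH, 0 °C → rt
Reagents that add atoms: none
Why: Wharton transposition: hydrazone 12 opens the oxirane to alkenyl diazene 13, which loses N2 and leaves C4=C5 and the C6 hydroxyl; the C6–O bond is never broken, so its configuration is retained, and the C3 silyl ether is too poor a leaving group to compete with the strained oxirane.

Step 8
Reactants: 14 allylic alcohol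
Product: 15 (1S,2S,3R,6S)-C6 methanesulfonate of 14
Conditions: Ms2O, Et3N, CH2Cl2, −20 → 0 °C
Reagents that add atoms: methanesulfonic anhydride, CS(=O)(=O)OS(C)(=O)=O
Why: Sulfonylation of the hindered secondary alcohol through sulfene; the anhydride is used so that no chloride is present to displace the allylic mesylate, and the C6 configuration is unchanged.

Step 9
Reactants: 15 C6 methanesulfonate
Product: 17 (1S,2S,3R,6S)-C1,C2-diol (C3–OTBS; C6–OMs; C7–OBz), via bipyridinium salt 16 (not isolated)
Conditions: TMSOTf, 2,2′-bipyridyl, CH2Cl2, 0 °C → rt; then H2O
Reagents that add atoms: none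
Why: Silyl triflate/2,2′-bipyridyl cleavage of a methylene acetal: silylation of the less hindered C2 oxygen opens the ring to the N-(alkoxymethyl)bipyridinium salt 16, which water hydrolyses with loss of formaldehyde; the medium is neither strongly acidic nor basic, so mesylate, benzoate and the TBS ether survive and the hydroxy mesylate does not close.

Step 10
Reactants: 17 C1,C2-diol
Product: 18 (1S,2S,3R,6S)-C2 methyl ether (C1–OH free; C3–OTBS; C6–OMs)
Conditions: MeOTf, 2,6-di-tert-butyl-4-methylpyridine, CH2Cl2, 0 °C → rt
Reagents that add atoms: methyl trifluoromethanesulfonate, COS(=O)(=O)C(F)(F)F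
Why: O-Alkylation with methyl triflate and a hindered non-nucleophilic pyridine: the secondary C2 hydroxyl reacts far faster than the tertiary C1 hydroxyl, and the base is too weak to close the oxirane or to cause acyl or silyl migration.

Step 11
Reactants: 18 C2 methyl ether
Product: 20 [(1R,2S,3R,6R)-3-hydroxy-2-methoxy-7-oxabicyclo[4.1.0]hept-4-en-1-yl]methyl benzoate, via silyl ether oxirane 19 (not isolated)
Conditions: DBU, THF, rt → 40 °C; then Bu4NF, AcOH, 0 °C → rt
Reagents that add atoms: none
Why: Intramolecular Williamson closure (3-exo-tet): the C1 oxygen displaces the antiperiplanar C6 mesylate with inversion, in a conformer that keeps all other substituents pseudo-equatorial, giving the oxirane cis to the C2 methoxy; buffered fluoride then removes the silyl group from 19 without opening the vinyl oxirane or cleaving the benzoate.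

Step 12
Reactants: 20 epoxy alcohol; 21 benzoyl chloride
Product: 22 [(1R,2S,3R,6R)-3-(benzoyloxy)-2-methoxy-7-oxabicyclo[4.1.0]hept-4-en-1-yl]methyl benzoate (target)
Conditions: BzCl, pyridine, 4-(dimethylamino)pyridine (cat.), CH2Cl2, 0 °C
Reagents that add atoms: none
Why: Acylation through the acylpyridinium ion; the secondary allylic C3 hydroxyl is the only free hydroxyl, and the mild base leaves the oxirane and the C7 benzoate untouched.

## Compound list

1 | 4-hydroxybenzyl alcohol | OCc1ccc(O)cc1 | starting material
2 | benzoic acid | OC(=O)c1ccccc1 | starting material
3 | 4-hydroxybenzyl benzoate | O=C(OCc1ccc(O)cc1)c1ccccc1 | intermediate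
4 | 4-[(benzoyloxy)methyl]-4-hydroxycyclohexa-2,5-dien-1-one (p-quinol) | O=C1C=CC(O)(COC(=O)c2ccccc2)C=C1 | intermediate
5 | formaldehyde (charged as paraformaldehyde) | C=O | starting material
6 | 4-[(benzoyloxy)methyl]-4-(hydroxymethoxy)cyclohexa-2,5-dien-1-one (formaldehyde hemiacetal of 4) | O=C1C=CC(OCO)(COC(=O)c2ccccc2)C=C1 | intermediate (not isolated)
7 | (3aS,7aS)-7a-[(benzoyloxy)methyl]-3a,7a-dihydro-1,3-benzodioxol-5(4H)-one; cis-fused methylene acetal enone, (1S,2S) | O=C1C[C@@H]2OCO[C@]2(COC(=O)c3ccccc3)C=C1 | intermediate
8 | (1S,2S)-silyl dienol ether of 7: C3=C4–OTBS, C5=C6 | CC(C)(C)[Si](C)(C)OC1=C[C@@H]2OCO[C@]2(COC(=O)c3ccccc3)C=C1 | intermediate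
9 | C3,C4-oxirane of 8, oxirane oxygen on the face opposite the dioxolane, OTBS on C4 | CC(C)(C)[Si](C)(C)O[C@]12O[C@H]1[C@@H]1OCO[C@]1(COC(=O)c3ccccc3)C=C2 | intermediate (not isolated)
10 | (1S,2S,3S)-3-(tert-butyldimethylsilyloxy) enone: C3–OTBS trans to C2–O, C4 ketone, C5=C6 | O=C1[C@@H](O[Si](C)(C)C(C)(C)C)[C@@H]2OCO[C@]2(COC(=O)c3ccccc3)C=C1 | intermediate
11 | (1R,2S,3S,5R,6S)-5,6-epoxy ketone: oxirane trans to the C1 oxygen | O=C1[C@@H](O[Si](C)(C)C(C)(C)C)[C@@H]2OCO[C@]2(COC(=O)c3ccccc3)[C@H]4O[C@@H]14 | intermediate
12 | C4 hydrazone of 11 | NN=C1[C@@H](O[Si](C)(C)C(C)(C)C)[C@@H]2OCO[C@]2(COC(=O)c3ccccc3)[C@H]4O[C@@H]14 | intermediate (not isolated)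
13 | alkenyl diazene: C4(N=NH)=C5, C6–OH | O[C@H]1C=C(N=N)[C@@H](O[Si](C)(C)C(C)(C)C)[C@@H]2OCO[C@]12COC(=O)c1ccccc1 | intermediate (not isolated)
14 | (1R,2S,3R,6S)-allylic alcohol: C4=C5, C6–OH trans to C1–O, C3–OTBS, methylene acetal | O[C@H]1C=C[C@@H](O[Si](C)(C)C(C)(C)C)[C@@H]2OCO[C@]12COC(=O)c1ccccc1 | intermediate
15 | (1S,2S,3R,6S)-C6 methanesulfonate of 14 | CS(=O)(=O)O[C@H]1C=C[C@@H](O[Si](C)(C)C(C)(C)C)[C@@H]2OCO[C@]12COC(=O)c1ccccc1 | intermediate
16 | ring-opened salt: C2–OSiMe3, C1–OCH2–(2,2′-bipyridin-1-ium) triflate (the regioisomer would give the same diol) | CS(=O)(=O)O[C@H]1C=C[C@@H](O[Si](C)(C)C(C)(C)C)[C@H](O[Si](C)(C)C)[C@@]1(OC[n+]2ccccc2-c2ccccn2)COC(=O)c1ccccc1.[O-]S(=O)(=O)C(F)(F)F | intermediate (not isolated)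
17 | (1S,2S,3R,6S)-C1,C2-cis-diol: C3–OTBS, C6–OMs, C7–OBz | CS(=O)(=O)O[C@H]1C=C[C@@H](O[Si](C)(C)C(C)(C)C)[C@H](O)[C@@]1(O)COC(=O)c1ccccc1 | intermediate
18 | (1S,2S,3R,6S)-C2 methyl ether of 17, C1–OH free | CS(=O)(=O)O[C@H]1C=C[C@@H](O[Si](C)(C)C(C)(C)C)[C@H](OC)[C@@]1(O)COC(=O)c1ccccc1 | intermediate
19 | [(1R,2S,3R,6R)-3-(tert-butyldimethylsilyloxy)-2-methoxy-7-oxabicyclo[4.1.0]hept-4-en-1-yl]methyl benzoate | CO[C@H]1[C@H](O[Si](C)(C)C(C)(C)C)C=C[C@H]2O[C@]21COC(=O)c1ccccc1 | intermediate (not isolated)
20 | [(1R,2S,3R,6R)-3-hydroxy-2-methoxy-7-oxabicyclo[4.1.0]hept-4-en-1-yl]methyl benzoate | CO[C@H]1[C@H](O)C=C[C@H]2O[C@]21COC(=O)c1ccccc1 | intermediate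
21 | benzoyl chloride | O=C(Cl)c1ccccc1 | starting material
22 | [(1R,2S,3R,6R)-3-(benzoyloxy)-2-methoxy-7-oxabicyclo[4.1.0]hept-4-en-1-yl]methyl benzoate | CO[C@H]1[C@H](OC(=O)c2ccccc2)C=C[C@H]2O[C@]21COC(=O)c1ccccc1 | target

## Step count and least certain steps

Total step count: 12. Longest linear sequence: 12 steps (1 → 22); the route is fully linear.

Step 3 (key step). Enantiotopic discrimination may be weak, because the unsubstituted hemiacetal carbon gives the catalyst no substituent to orient and an uncatalysed closure can compete. The quinol hydroxyl may also be tied up as oligo(oxymethylene) hemiacetals that cannot cyclise, and slow retro-oxa-Michael reaction could erode the enantiomeric purity. Fallback, from 4 back to 7, with a boron tether in place of the hemiacetal: 4 is treated with phenylboronic acid and a chiral bifunctional amine–thiourea, 1-[3,5-bis(trifluoromethyl)phenyl]-3-[trans-2-(dimethylamino)cyclohexyl]thiourea, whose handedness is selected for F1. The boronic hemiester oxygen adds to C2 (oxa-Michael addition of a boronate as hydroxide equivalent to a γ-hydroxy enone) and gives the cyclic phenylboronate F1. Transesterification with pinacol releases the cis-diol enone F2. Acetal exchange with dimethoxymethane (TMSOTf cat., CH2Cl2, 0 °C) then gives 7.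

Step 5. The peracid may attack C3 from the dioxolane face (poor facial selectivity, since the bias comes only from the neighbouring ring), or the dienol ether may be protodesilylated back to 7 before it is oxidised. Fallback, from 7 back to 10, by oxidation through a manganese enolate under equilibrating conditions: Mn(OAc)3 in benzene at reflux acetoxylates the enone at C3 (α′-acetoxylation of enones), giving the α′-acetoxy enone F3 with the acetate in the more stable position trans to C2–O. Acid-catalysed methanolysis (AcCl cat., MeOH, 0 °C) frees the α′-hydroxy enone F4. TBSOTf with 2,6-lutidine gives 10.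

Step 6. The peroxide anion may add to C6 from the face of the C1 oxygen, because C1 is quaternary and carries a substituent on each face. The base may also epimerise C3 or expel the C2 oxygen by β-elimination. Fallback, from 7 back to 14, setting C3 and C6 together in a cycloaddition: Tf2O with 2,6-di-tert-butyl-4-methylpyridine converts 7 into the dienyl triflate F5. Pd(OAc)2, PPh3, HCO2H and Et3N reduce it to the cyclohexa-3,5-diene F6. Singlet oxygen (O2, 5,10,15,20-tetraphenylporphyrin, hν, CH2Cl2, −20 °C) adds across C3 and C6 anti to both allylic oxygens of the dioxolane to give the endoperoxide F7. Thiourea in MeOH reduces the O–O bond to the ene-1,4-diol F8. TBSCl with imidazole silylates the less hindered C3 hydroxyl and gives 14.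

Step 7. Hydrazone formation at the hindered C4 ketone may be slow, so that hydrazinolysis of the C7 benzoate and azine formation take over, and the fragmentation of the diazene may proceed with low efficiency. Fallback, from 11 back to 14, by a radical opening of the oxirane: NaBH4 with CeCl3 (MeOH, −40 °C) reduces 11 to the epoxy alcohol F9 (either C4 epimer serves, since C4 becomes sp2). 1,1′-Thiocarbonyldiimidazole gives the imidazolylthiocarbonate F10. Bu3SnH with azobisisobutyronitrile (toluene, 80 °C) generates the C4 radical, which opens the C5–O bond; the C6 alkoxyl radical takes up hydrogen and gives 14.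

Step 9. The hindered acetal may open incompletely under the mild silyl triflate conditions, and forcing them may ionise the allylic mesylate or remove the silyl ether. Fallback, from 14 back to 17, by exchanging the acetal one step earlier, where no allylic sulfonate restricts the Lewis acid: Me2BBr with Et3N (CH2Cl2, −78 °C), then aqueous NaHCO3, cleaves the methylene acetal of 14 to the triol F11. 2-Methoxypropene with pyridinium p-toluenesulfonate bridges only the cis C1/C2 hydroxyls and gives the acetonide alcohol F12. Ms2O with Et3N gives the acetonide mesylate F13. Aqueous AcOH at rt removes the acetonide and gives 17.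

## Further compounds

F1 | step 3 | cyclic phenylboronate bridging C1–O and C2–O of the enone (boron analogue of 7) | O=C1C[C@@H]2OB(c3ccccc3)O[C@]2(COC(=O)c3ccccc3)C=C1
F2 | step 3 | cis-C1,C2-diol enone: C1–OH and C2–OH on one face, C4 ketone, C5=C6, C7H2OBz on C1 | O=C1C[C@H](O)[C@@](O)(COC(=O)c2ccccc2)C=C1
F3 | step 5 | α′-acetoxy enone: C3–OAc trans to C2–O, methylene acetal as in 7 | O=C1[C@@H](OC(C)=O)[C@@H]2OCO[C@]2(COC(=O)c3ccccc3)C=C1
F4 | step 5 | α′-hydroxy enone: C3–OH trans to C2–O, methylene acetal as in 7 | O=C1[C@@H](O)[C@@H]2OCO[C@]2(COC(=O)c3ccccc3)C=C1
F5 | step 6 | dienyl triflate: C3=C4–OTf, C5=C6, methylene acetal as in 7 | O=S(=O)(OC1=C[C@@H]2OCO[C@]2(COC(=O)c3ccccc3)C=C1)C(F)(F)F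
F6 | step 6 | cyclohexa-3,5-diene with cis-fused C1,C2 methylene acetal and C7H2OBz on C1 | C1=C[C@@H]2OCO[C@]2(COC(=O)c3ccccc3)C=C1
F7 | step 6 | endoperoxide: O–O bridge from C3 to C6 on the face opposite the dioxolane, C4=C5 | O1O[C@H]2C=C[C@@H]1[C@@H]1OCO[C@]21COC(=O)c1ccccc1
F8 | step 6 | ene-1,4-diol: C3–OH and C6–OH both trans to the dioxolane oxygens, C4=C5 | O[C@H]1C=C[C@@H](O)[C@@H]2OCO[C@]12COC(=O)c1ccccc1
F9 | step 7 | epoxy alcohol: C4–OH cis to the C5,C6-oxirane, C3–OTBS, methylene acetal | O[C@H]1[C@@H](O[Si](C)(C)C(C)(C)C)[C@@H]2OCO[C@]2(COC(=O)c3ccccc3)[C@H]4O[C@@H]14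
F10 | step 7 | O-(imidazol-1-ylthiocarbonyl) derivative of F9 at C4 | S=C(n1ccnc1)O[C@H]1[C@@H](O[Si](C)(C)C(C)(C)C)[C@@H]2OCO[C@]2(COC(=O)c3ccccc3)[C@H]4O[C@@H]14
F11 | step 9 | triol: C1–OH and C2–OH cis, C6–OH trans to C1–OH, C3–OTBS, C4=C5 | O[C@H]1C=C[C@@H](O[Si](C)(C)C(C)(C)C)[C@H](O)[C@@]1(O)COC(=O)c1ccccc1
F12 | step 9 | C1,C2-acetonide with free C6–OH | O[C@H]1C=C[C@@H](O[Si](C)(C)C(C)(C)C)[C@@H]2OC(C)(C)O[C@]12COC(=O)c1ccccc1
F13 | step 9 | C1,C2-acetonide C6 methanesulfonate | CS(=O)(=O)O[C@H]1C=C[C@@H](O[Si](C)(C)C(C)(C)C)[C@@H]2OC(C)(C)O[C@]12COC(=O)c1ccccc1
A1 | alternative 1 | benzoic acid | OC(=O)c1ccccc1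
A2 | alternative 1 | methyl 1-hydroxycyclohexa-2,5-diene-1-carboxylate | COC(=O)C1(O)C=CCC=C1
A3 | alternative 1 | syn 2,3-epoxy alcohol ester: C2,C3-oxirane cis to C1–OH, C5=C6, CO2Me on C1 | COC(=O)[C@@]1(O)C=CC[C@@H]2O[C@H]12
A4 | alternative 2 | (1S,2R)-1,2-dihydroxycyclohexa-3,5-diene-1-carboxylic acid | OC(=O)[C@]1(O)C=CC=C[C@H]1O
A5 | alternative 3 | D-fructose (open-chain form) | OC[C@@H](O)[C@@H](O)[C@H](O)C(=O)CO
A6 | alternative 3 | open-chain iodo aldehyde: (Z)-C4=C5–I, C3–OBz, C2–OMe, C1 spiro-oxirane to C7, C6 aldehyde | I/C=C\[C@@H](OC(=O)c1ccccc1)[C@H](OC)[C@@]1(C=O)CO1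
A7 | alternative 3 | spiro-epoxy cyclohexenol: C6–OH trans to the C1–C7 oxirane oxygen, C4=C5, C3–OBz, C2–OMe | O[C@@H]1C=C[C@@H](OC(=O)c2ccccc2)[C@H](OC)[C@]13CO3
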